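The C6 oxygen sits on a carbon linked to the (E)-C1=C10 alkene through C7, C8 and C9, so the ten-membered ring is the product of an oxy-Cope rearrangement. One anionic [3,3] shift of a six-membered carbinol makes C8–C9, cuts C1–C6, expands the ring by four atoms, fixes the E-alkene and, on protonation, C7. The precursor is an (R)-carvone-derived cyclohexanol with a 3-methylbuta-1,3-dien-2-yl group on the carbinol carbon, a trans isopropenyl group next to it and a cis-fused methyl oxirane that later unmasks the C3 oxygen and the (4E)-alkene. No enolate is formed next to the isopropenyl-bearing centre before the key step.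

Key step: step 9

Assumption: ten-membered compounds carry germacrane numbers (ring C1–C10, methyls on C10 and C4, isopropenyl on C7, C11 its central carbon), and the tiglate is (E)-2-methylbut-2-enoate.

Step 1
Reactants: 1 (R)-(−)-carvone
Product: 2 (1R,5R)-2-methyl-5-(prop-1-en-2-yl)cyclohex-2-en-1-ol (cis-carveol)
Conditions: NaBH4, CeCl3·7H2O, MeOH, 0 °C
Reagents that add atoms: none
Why: Luche 1,2-reduction of the enone, with axial hydride attack placing the hydroxyl cis to the isopropenyl group; this carbinol centre is removed again in step 6, so its configuration carries no weight.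

Step 2
Reactants: 2 cis-carveol
Product: 3 (1R,5R)-2-methyl-5-(prop-1-en-2-yl)cyclohex-2-en-1-yl acetate
Conditions: Ac2O, pyridine, DMAP (cat.), CH2Cl2, 0 °C to rt
Reagents that add atoms: acetic anhydride, CC(=O)OC(C)=O
Why: DMAP-catalysed acylation caps the allylic alcohol, so that the oxidant of step 3 can only attack the ring methylene.

Step 3
Reactants: 3 cis-carveyl acetate
Product: 4 (1R,5R)-2-methyl-4-oxo-5-(prop-1-en-2-yl)cyclohex-2-en-1-yl acetate
Conditions: CrO3, 3,5-dimethylpyrazole, CH2Cl2, −20 °C
Reagents that add atoms: chromium trioxide, O=[Cr](=O)=O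
Why: Allylic oxidation with the CrO3–3,5-dimethylpyrazole complex turns the one ring CH2 allylic to the trisubstituted alkene into the enone carbonyl, and under these non-basic conditions the neighbouring isopropenyl-bearing centre keeps its configuration.

Step 4
Reactants: 5 2-methylbut-1-en-3-yne
Product: 7 2-bromo-3-methylbuta-1,3-diene, via bromoalkenylborane 6 (not isolated)
Conditions: B-Br-9-BBN, CH2Cl2, 0 °C; then AcOH, 0 °C to rt
Reagents that add atoms: B-bromo-9-borabicyclo[3.3.1]nonane, BrB1C2CCCC1CCC2
Why: Hara–Suzuki bromoboration adds B–Br syn and in the Markovnikov sense across the terminal alkyne only, and protodeboronation with acetic acid leaves the 2-bromo-1,3-diene.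

Step 5
Reactants: 7 2-bromo-3-methylbuta-1,3-diene; 4 acetoxy enone
Product: 11 (1R,4R,6R)-3-methyl-1-(3-methylbuta-1,3-dien-2-yl)-6-(prop-1-en-2-yl)cyclohex-2-ene-1,4-diol, via dienyllithium 8 (not isolated), via dienylcerium dichloride 9 (not isolated), via hydroxy acetate 10 (not isolated)
Conditions: 7, t-BuLi (2 equiv), Et2O, −78 °C; CeCl3, THF, −78 °C; add 4, −78 °C; then MeOH, K2CO3, 0 °C to rt
Reagents that add atoms: none
Why: Lithium–bromine exchange and transmetalation give a weakly basic organocerium reagent that adds 1,2 to the enone carbonyl from the face opposite to the adjacent isopropenyl group, which sets the tertiary carbinol with the two alkenyl groups trans; base-catalysed transesterification then frees the secondary hydroxyl.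

Step 6
Reactants: 11 diol
Product: 14 (1R,2R)-5-methyl-1-(3-methylbuta-1,3-dien-2-yl)-2-(prop-1-en-2-yl)cyclohex-4-en-1-ol, via sulfonylhydrazine 12 (not isolated), via allylic diazene 13 (not isolated)
Conditions: PPh3, DEAD, NBSH (2-nitrobenzenesulfonylhydrazide), N-methylmorpholine, −30 °C to rt
Reagents that add atoms: none
Why: Myers reductive 1,3-transposition, in which Mitsunobu displacement of the secondary allylic hydroxyl (the tertiary one is inert), loss of sulfinic acid and retro-ene extrusion of N2 deliver hydrogen to the ring carbon next to the carbinol and move the alkene one position away, with no ketone present that could epimerise the isopropenyl-bearing centre.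

Step 7
Reactants: 14 tertiary alcohol
Product: 15 trimethylsilyl ether of 14
Conditions: TMS-imidazole, CH2Cl2, rt
Reagents that add atoms: N-(trimethylsilyl)imidazole, C[Si](C)(C)n1ccnc1
Why: Neutral silylation converts the tertiary hydroxyl, which would steer a peracid to its own face, into a bulky axial group that shields that face.

Step 8
Reactants: 15 silyl ether
Product: 17 (1R,2R,4S,5R)-4,5-epoxy-5-methyl-1-(3-methylbuta-1,3-dien-2-yl)-2-(prop-1-en-2-yl)cyclohexan-1-ol, via epoxy silyl ether 16 (not isolated)
Conditions: mCPBA (1.0 equiv), NaHCO3, CH2Cl2, −20 °C; then K2CO3, MeOH, 0 °C to rt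
Reagents that add atoms: meta-chloroperbenzoic acid, OOC(=O)c1cccc(Cl)c1
Why: Prilezhaev epoxidation picks the only trisubstituted alkene and should come from the ring face opposite to the axial C1 silyloxy group, which sets C4 and C5 with the oxirane trans to the C1 oxygen and to the isopropenyl group; methanolysis then removes the silyl group.

Step 9
Reactants: 17 epoxy dialkenyl cyclohexanol
Product: 20 (3S,4R,7S,1(10)E)-3,4-epoxygermacra-1(10),11-dien-6-one, via potassium alkoxide 18 (not isolated), via potassium enolate 19 (not isolated)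
Conditions: KH, 18-crown-6, THF, 0 °C to rt; then AcOH, THF, −78 °C
Reagents that add atoms: none
Why: Deprotonation gives alkoxide 18, whose oxyanion weakens the adjacent ring bond (C1–C6 in germacrane numbers) so that the [3,3]-sigmatropic shift runs at or below room temperature: C8–C9 forms, C1–C6 breaks, and the six-membered ring opens out to the ten-membered dienolate 19. The closest known reaction type is the anionic oxy-Cope ring expansion of trans-1,2-dialkenylcyclohexanols to (E)-cyclodec-5-enones. The ten-membered ring is formed by four-atom ring expansion, not by cyclisation, through a six-centre chair transition state in which the dienyl and isopropenyl groups are both equatorial on the cyclohexane. That chair needs the trans-dialkenyl arrangement fixed in step 5, and it gives the (E)-C1=C10 alkene and an enolate whose C6=C7 bond is held as a trans-cycloalkene unit; since neither the oxygen nor the isopropenyl group can swing through the ring, only one face of C7 is exposed, and protonation there at −78 °C should set C7 as 7S by transfer of chirality from the two carbinol-side stereocentres of 17. Kinetic protonation of the dienolate at its α-carbon C7, not at the terminal CH2, keeps the isopropenyl group out of conjugation, and enolate formation makes the step irreversible. The oxirane is a spectator that has to survive, so low temperature and a short reaction time are chosen to outrun its attack by the alkoxide or the enolate.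

Step 10
Reactants: 20 epoxy ketone
Product: 21 (3S,7S,1(10)E,4E)-3-hydroxygermacra-1(10),4,11-trien-6-one
Conditions: DBU (0.2 equiv), CH2Cl2, −20 to 0 °C
Reagents that add atoms: none
Why: E1cB opening of the β,γ-epoxy ketone, in which enolisation towards C5 expels the C4 oxygen faster than C7 can enolise; because the former cis-oxirane holds C2–C3–C4–C5 syn, the ring can only place C3 anti to C6, which gives the (4E)-enone with the C3–O bond untouched.

Step 11
Reactants: 21 hydroxy enone
Product: 22 (3S,7S,1(10)E,4E)-6-oxogermacra-1(10),4,11-trien-3-yl (E)-2-methylbut-2-enoate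
Conditions: tigloyl chloride, pyridine, DMAP (cat.), CH2Cl2, 0 °C
Reagents that add atoms: (E)-2-methylbut-2-enoyl chloride, C/C=C(\C)C(Cl)=O
Why: Acylation of the C3 allylic alcohol through the acylpyridinium ion (DMAP catalysis) at 0 °C, where pyridine is too weak a base to epimerise C7 or to shift the tiglate double bond.

Step 12
Reactants: 22 enone tiglate
Product: 23 (3S,6S,7S,1(10)E,4E)-6-hydroxygermacra-1(10),4,11-trien-3-yl (E)-2-methylbut-2-enoate
Conditions: NaBH4, CeCl3·7H2O, MeOH, −78 °C
Reagents that add atoms: none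
Why: Luche 1,2-reduction; the twisted enone carbonyl stands roughly perpendicular to the ring with C4 and C8 on its inner side and the C4 methyl over the inner trajectory, so hydride should arrive from outside the ring and set C6 with its oxygen cis to the C7 isopropenyl group, as in the target.

Step 13
Reactants: 23 allylic alcohol
Product: 24 (3S,4R,5R,6R,7S,1(10)E)-4,5-epoxy-6-hydroxygermacra-1(10),11-dien-3-yl (E)-2-methylbut-2-enoate
Conditions: Ti(OiPr)4 (0.5 equiv), D-(−)-DIPT (0.6 equiv), t-BuOOH, 4 Å MS, CH2Cl2, −20 °C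
Reagents that add atoms: tert-butyl hydroperoxide, CC(C)(C)OO
Why: Sharpless epoxidation, in which the titanium-bound C6 hydroxyl delivers oxygen only to the adjacent C4=C5 alkene on its outer face; with D-(−)-DIPT this carbinol is the fast-reacting antipode, which should give the erythro 4,5-trans-oxirane (4R,5R) and leave the C1=C10, isopropenyl and tiglate alkenes alone.

Step 14
Reactants: 24 epoxy alcohol
Product: 25 (3S,4R,5R,6R,7S,1(10)E)-6-acetoxy-4,5-epoxygermacra-1(10),11-dien-3-yl (E)-2-methylbut-2-enoate (CNP0400048.1)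
Conditions: Ac2O, pyridine, DMAP (cat.), CH2Cl2, 0 °C
Reagents that add atoms: acetic anhydride, CC(=O)OC(C)=O
Why: DMAP-catalysed acetylation of the one remaining hydroxyl under mild base, which the oxirane and the tiglate tolerate.

Compound list
1 | (R)-(−)-carvone, (5R)-2-methyl-5-(prop-1-en-2-yl)cyclohex-2-en-1-one | CC1=CC[C@H](CC1=O)C(C)=C | starting material
2 | (1R,5R)-2-methyl-5-(prop-1-en-2-yl)cyclohex-2-en-1-ol (cis-carveol) | CC1=CC[C@H](C[C@H]1O)C(C)=C | intermediate
3 | (1R,5R)-2-methyl-5-(prop-1-en-2-yl)cyclohex-2-en-1-yl acetate | CC1=CC[C@H](C[C@H]1OC(C)=O)C(C)=C | intermediate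
4 | (1R,5R)-2-methyl-4-oxo-5-(prop-1-en-2-yl)cyclohex-2-en-1-yl acetate | CC1=CC(=O)[C@H](C[C@H]1OC(C)=O)C(C)=C | intermediate
5 | 2-methylbut-1-en-3-yne | C=C(C)C#C | starting material
6 | 9-[(Z)-2-bromo-3-methylbuta-1,3-dien-1-yl]-9-borabicyclo[3.3.1]nonane | Br/C(C(C)=C)=C\B1C2CCCC1CCC2 | intermediate (not isolated)
7 | 2-bromo-3-methylbuta-1,3-diene | C=C(C)C(Br)=C | intermediate
8 | (3-methylbuta-1,3-dien-2-yl)lithium | [Li]C(=C)C(C)=C | intermediate (not isolated)
9 | dichloro(3-methylbuta-1,3-dien-2-yl)cerium | Cl[Ce](Cl)C(=C)C(C)=C | intermediate (not isolated)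
10 | (1R,4R,5R)-4-hydroxy-2-methyl-4-(3-methylbuta-1,3-dien-2-yl)-5-(prop-1-en-2-yl)cyclohex-2-en-1-yl acetate | C=C(C)C(=C)[C@@]1(O)C=C(C)[C@H](OC(C)=O)C[C@@H]1C(C)=C | intermediate (not isolated)
11 | (1R,4R,6R)-3-methyl-1-(3-methylbuta-1,3-dien-2-yl)-6-(prop-1-en-2-yl)cyclohex-2-ene-1,4-diol | C=C(C)C(=C)[C@@]1(O)C=C(C)[C@H](O)C[C@@H]1C(C)=C | intermediate
12 | N-[(1S,4R,5R)-4-hydroxy-2-methyl-4-(3-methylbuta-1,3-dien-2-yl)-5-(prop-1-en-2-yl)cyclohex-2-en-1-yl]-2-nitrobenzenesulfonohydrazide (alkylated on the sulfonyl nitrogen) | C=C(C)C(=C)[C@@]1(O)C=C(C)[C@@H](N(N)S(=O)(=O)c2ccccc2[N+](=O)[O-])C[C@@H]1C(C)=C | intermediate (not isolated)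
13 | [(1S,4R,5R)-4-hydroxy-2-methyl-4-(3-methylbuta-1,3-dien-2-yl)-5-(prop-1-en-2-yl)cyclohex-2-en-1-yl]diazene | C=C(C)C(=C)[C@@]1(O)C=C(C)[C@@H](N=N)C[C@@H]1C(C)=C | intermediate (not isolated)
14 | (1R,2R)-5-methyl-1-(3-methylbuta-1,3-dien-2-yl)-2-(prop-1-en-2-yl)cyclohex-4-en-1-ol | C=C(C)C(=C)[C@@]1(O)CC(C)=CC[C@@H]1C(C)=C | intermediate
15 | trimethyl{[(1R,2R)-5-methyl-1-(3-methylbuta-1,3-dien-2-yl)-2-(prop-1-en-2-yl)cyclohex-4-en-1-yl]oxy}silane | C=C(C)C(=C)[C@@]1(O[Si](C)(C)C)CC(C)=CC[C@@H]1C(C)=C | intermediate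
16 | trimethylsilyl ether of 17 (oxirane trans to the silyloxy group) | C=C(C)C(=C)[C@@]1(O[Si](C)(C)C)C[C@@]2(C)O[C@H]2C[C@@H]1C(C)=C | intermediate (not isolated)
17 | (1R,2R,4S,5R)-4,5-epoxy-5-methyl-1-(3-methylbuta-1,3-dien-2-yl)-2-(prop-1-en-2-yl)cyclohexan-1-ol | C=C(C)C(=C)[C@@]1(O)C[C@@]2(C)O[C@H]2C[C@@H]1C(C)=C | intermediate (key-step precursor)
18 | potassium alkoxide of 17 | C=C(C)C(=C)[C@@]1([O-])C[C@@]2(C)O[C@H]2C[C@@H]1C(C)=C.[K+] | intermediate (not isolated)
19 | potassium (3S,4R,1(10)E,6E)-3,4-epoxygermacra-1(10),6,11-trien-6-olate | C=C(C)/C1=C(/[O-])C[C@@]2(C)O[C@H]2C/C=C(C)/CC1.[K+] | intermediate (not isolated)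
20 | (3S,4R,7S,1(10)E)-3,4-epoxygermacra-1(10),11-dien-6-one | C=C(C)[C@@H]1CC/C(C)=C/C[C@@H]2O[C@]2(C)CC1=O | intermediate (key-step product)
21 | (3S,7S,1(10)E,4E)-3-hydroxygermacra-1(10),4,11-trien-6-one | C=C(C)[C@@H]1CC/C(C)=C/C[C@H](O)/C(C)=C/C1=O | intermediate
22 | (3S,7S,1(10)E,4E)-6-oxogermacra-1(10),4,11-trien-3-yl (E)-2-methylbut-2-enoate | C=C(C)[C@@H]1CC/C(C)=C/C[C@H](OC(=O)/C(C)=C/C)/C(C)=C/C1=O | intermediate
23 | (3S,6S,7S,1(10)E,4E)-6-hydroxygermacra-1(10),4,11-trien-3-yl (E)-2-methylbut-2-enoate (C6 has the spatial arrangement of the target; the descriptor is S only while C5 is sp2) | C=C(C)[C@@H]1CC/C(C)=C/C[C@H](OC(=O)/C(C)=C/C)/C(C)=C/[C@@H]1O | intermediate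
24 | (3S,4R,5R,6R,7S,1(10)E)-4,5-epoxy-6-hydroxygermacra-1(10),11-dien-3-yl (E)-2-methylbut-2-enoate | C=C(C)[C@@H]1CC/C(C)=C/C[C@H](OC(=O)/C(C)=C/C)[C@@]2(C)O[C@@H]2[C@@H]1O | intermediate
25 | (3S,4R,5R,6R,7S,1(10)E)-6-acetoxy-4,5-epoxygermacra-1(10),11-dien-3-yl (E)-2-methylbut-2-enoate, CNP0400048.1 | C=C(C)[C@@H]1CC/C(C)=C/C[C@H](OC(=O)/C(C)=C/C)[C@@]2(C)O[C@@H]2[C@@H]1OC(C)=O | target

Total step count: 14. Longest linear sequence: 13 steps (steps 1–3 and 5–14, from carvone 1 to 25); step 4 is the one-step side branch.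

Steps most likely to fail

Step 9. The oxirane may be opened intramolecularly by the alkoxide before the rearrangement or by the enolate after it, or the C7 configuration may be lost by protonation at the wrong atom or by equilibration. The fallback expands the ring before the oxirane is made. It sets out from 14, which is rearranged with KH and 18-crown-6 in THF to (7S,1(10)E,3Z)-germacra-1(10),3,11-trien-6-one F1, C7 being set in the same way. NaBH4 reduction gives the C6 alcohol (6S,7S,1(10)E,3Z)-germacra-1(10),3,11-trien-6-ol F2. VO(acac)2 with t-BuOOH then epoxidises the homoallylic C3=C4 alkene from the hydroxyl face to (3S,4R,6S,7S,1(10)E)-3,4-epoxygermacra-1(10),11-dien-6-ol F3. Which C6 epimer directs to the 3S,4R face would have to be established; the other epimer would be reached with L-Selectride. Dess–Martin oxidation buffered with NaHCO3 comes back to the route at 20.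

Step 8. Oxygen may be delivered syn to the silyloxy group, or the diene or isopropenyl alkenes may compete for the peracid. The fallback sets the oxirane by hydroxyl direction before the diene is attached. It sets out from 4: SmI2 in THF/MeOH at −78 °C removes the γ-acetoxy group reductively, and kinetic α-protonation of the dienolate gives (R)-5-methyl-2-(prop-1-en-2-yl)cyclohex-4-en-1-one F4. NaBH4 should give mainly the trans alcohol (1S,2R)-5-methyl-2-(prop-1-en-2-yl)cyclohex-4-en-1-ol F5. VO(acac)2 with t-BuOOH delivers oxygen to the homoallylic ring alkene from the hydroxyl face, anti to the isopropenyl group, giving (1S,2R,4S,5R)-4,5-epoxy-5-methyl-2-(prop-1-en-2-yl)cyclohexan-1-ol F6. Buffered Dess–Martin oxidation gives (2R,4S,5R)-4,5-epoxy-5-methyl-2-(prop-1-en-2-yl)cyclohexan-1-one F7. The organocerium reagent 9, made from 7 as in step 5, adds trans to the isopropenyl group at −78 °C and comes back to the route at 17.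

Step 12. Hydride may be delivered to the wrong carbonyl face, giving the C6 epimer, whose hydroxyl would then steer the epoxidation to the wrong alkene face. The fallback reverses the order and lets the oxirane control C6. It sets out from 22: Weitz–Scheffer epoxidation of the enone with t-BuOOH and DBU in CH2Cl2 should give, by attack on the outer face, (3S,4R,5S,7S,1(10)E)-4,5-epoxy-6-oxogermacra-1(10),11-dien-3-yl (E)-2-methylbut-2-enoate F8. Zn(BH4)2 in Et2O at −20 °C reduces it under chelation between the carbonyl and oxirane oxygens to the erythro epoxy alcohol, which comes back to the route at 24.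

Further compounds
F1 | step 9 | (7S,1(10)E,3Z)-germacra-1(10),3,11-trien-6-one | C=C(C)[C@@H]1CC/C(C)=C/C/C=C(C)\CC1=O
F2 | step 9 | (6S,7S,1(10)E,3Z)-germacra-1(10),3,11-trien-6-ol | C=C(C)[C@@H]1CC/C(C)=C/C/C=C(C)\C[C@@H]1O
F3 | step 9 | (3S,4R,6S,7S,1(10)E)-3,4-epoxygermacra-1(10),11-dien-6-ol | C=C(C)[C@@H]1CC/C(C)=C/C[C@@H]2O[C@]2(C)C[C@@H]1O
F4 | step 8 | (R)-5-methyl-2-(prop-1-en-2-yl)cyclohex-4-en-1-one | CC1=CC[C@H](C(C)=C)C(=O)C1
F5 | step 8 | (1S,2R)-5-methyl-2-(prop-1-en-2-yl)cyclohex-4-en-1-ol | CC1=CC[C@H](C(C)=C)[C@@H](O)C1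
F6 | step 8 | (1S,2R,4S,5R)-4,5-epoxy-5-methyl-2-(prop-1-en-2-yl)cyclohexan-1-ol | O[C@H]1C[C@@]2(C)O[C@H]2C[C@@H]1C(C)=C
F7 | step 8 | (2R,4S,5R)-4,5-epoxy-5-methyl-2-(prop-1-en-2-yl)cyclohexan-1-one | O=C1C[C@@]2(C)O[C@H]2C[C@@H]1C(C)=C
F8 | step 12 | (3S,4R,5S,7S,1(10)E)-4,5-epoxy-6-oxogermacra-1(10),11-dien-3-yl (E)-2-methylbut-2-enoate | C=C(C)[C@@H]1CC/C(C)=C/C[C@H](OC(=O)/C(C)=C/C)[C@@]2(C)O[C@@H]2C1=O
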